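**Retrosynthetic overview**
- Target 15 ← hydrogenolysis of the tribenzyl depsidone 14 ← carbodiimide lactonisation of seco acid 13 (seven-membered ring, closed last).
- 13 ← one-flask Diels–Alder benzannulation / aromatisation / lactonisation of diene 11 with ynoate 10: ring B and the five-membered lactone form together.
- The diaryl ether oxygen is carried in as the 4-aryloxy group of β-keto ester 8, so no aryl–oxygen coupling is needed.
- 8 ← phenol 5 (ring A) + methyl 4-chloroacetoacetate 6, then C-benzyloxymethylation; 5 ← 2,6-dihydroxy-4-methylbenzoic acid 1 in four steps.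
- Ring order: ring A bought; ring B + phthalide lactone (step 8); dioxepinone (step 9).

Assumption: the target has no stereocentre and no stable atropisomerism, so it is one achiral compound and no enantiocontrol is needed; 1, 6, 9 and all reagents are taken as commercial.

**Route**

Step 1
Reactants: 1 2,6-dihydroxy-4-methylbenzoic acid
Product: 2 benzyl 2-(benzyloxy)-6-hydroxy-4-methylbenzoate
Conditions: BnBr (2.05 equiv), K2CO3, DMF, 0 °C to rt
Reagents that add atoms: benzyl bromide, BrCc1ccccc1
Why: The carboxylate is alkylated first and one of the two equivalent phenols second, after which the remaining phenol is locked in a hydrogen bond to the ester carbonyl and stays free (carboxylate alkylation plus selective Williamson mono-etherification).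

Step 2
Reactants: 2 benzyl 2-(benzyloxy)-6-hydroxy-4-methylbenzoate
Product: 3 benzyl 6-(benzyloxy)-3-formyl-2-hydroxy-4-methylbenzoate
Conditions: MgCl2, Et3N, (CH2O)n, MeCN, reflux
Reagents that add atoms: formaldehyde (as paraformaldehyde), C=O
Why: Magnesium-phenoxide-directed ortho-formylation (Casnati–Skattebøl) reacts only ortho to the free phenol, and the single open ortho position is the one next to the methyl group and para to the benzyloxy group.

Step 3
Reactants: 3 benzyl 6-(benzyloxy)-3-formyl-2-hydroxy-4-methylbenzoate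
Product: 4 4-(benzyloxy)-3-[(benzyloxy)carbonyl]-2-hydroxy-6-methylbenzoic acid
Conditions: NaClO2, NaH2PO4, 2-methylbut-2-ene, t-BuOH/THF/H2O, 0 °C to rt
Reagents that add atoms: sodium chlorite, [Na+].[O-]Cl=O
Why: Lindgren–Kraus–Pinnick oxidation converts the salicylaldehyde to the acid under buffered conditions that leave phenol, benzyl ether and benzyl ester alone, with the alkene trapping HOCl before it chlorinates the ring.

Step 4
Reactants: 4 4-(benzyloxy)-3-[(benzyloxy)carbonyl]-2-hydroxy-6-methylbenzoic acid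
Product: 5 3-benzyl 1-[2-(trimethylsilyl)ethyl] 4-(benzyloxy)-2-hydroxy-6-methylbenzene-1,3-dicarboxylate
Conditions: Me3SiCH2CH2OH, PPh3, DIAD, THF, 0 °C to rt
Reagents that add atoms: 2-(trimethylsilyl)ethanol, C[Si](C)(C)CCO
Why: Mitsunobu esterification forms the C–O bond at the primary carbinol carbon, so the hindrance of the 2,6-disubstituted acid is irrelevant and the far more acidic CO2H reacts before the chelated phenol; this ester is chosen because fluoride releases it in step 8.

Step 5
Reactants: 5 3-benzyl 1-[2-(trimethylsilyl)ethyl] 4-(benzyloxy)-2-hydroxy-6-methylbenzene-1,3-dicarboxylate; 6 methyl 4-chloro-3-oxobutanoate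
Product: 7 3-benzyl 1-[2-(trimethylsilyl)ethyl] 4-(benzyloxy)-2-(4-methoxy-2,4-dioxobutoxy)-6-methylbenzene-1,3-dicarboxylate
Conditions: K2CO3, KI (cat.), DMF, rt to 40 °C
Reagents that add atoms: none
Why: Williamson etherification of the acidic phenoxide with an SN2-activated α-chloro ketone under iodide catalysis, where the carbonate base deprotonates the keto ester only at C-2 so that no carbanion next to the aryloxy group can attack the ring esters.

Step 6
Reactants: 7 3-benzyl 1-[2-(trimethylsilyl)ethyl] 4-(benzyloxy)-2-(4-methoxy-2,4-dioxobutoxy)-6-methylbenzene-1,3-dicarboxylate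
Product: 8 3-benzyl 1-[2-(trimethylsilyl)ethyl] 4-(benzyloxy)-2-{3-[(benzyloxy)methyl]-4-methoxy-2,4-dioxobutoxy}-6-methylbenzene-1,3-dicarboxylate
Conditions: NaH (1.0 equiv), THF, 0 °C; BnOCH2Cl
Reagents that add atoms: benzyl chloromethyl ether, ClCOCc1ccccc1
Why: The sodium enolate of the β-keto ester, a tight ion pair in THF, is alkylated at carbon by the chloromethyl ether (enolate C-alkylation), and the new stereocentre is formed racemic and is erased when this carbon becomes aromatic in step 8.

Step 7
Reactants: 9 methyl 4-hydroxybut-2-ynoate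
Product: 10 methyl 4-[(tert-butyldimethylsilyl)oxy]but-2-ynoate
Conditions: t-BuMe2SiCl, imidazole, CH2Cl2, 0 °C to rt
Reagents that add atoms: tert-butyldimethylsilyl chloride, CC(C)(C)[Si](C)(C)Cl
Why: Standard silylation masks the alcohol, which would otherwise protonate the silyl ketene acetal of the diene in step 8.

Step 8
Reactants: 8 3-benzyl 1-[2-(trimethylsilyl)ethyl] 4-(benzyloxy)-2-{3-[(benzyloxy)methyl]-4-methoxy-2,4-dioxobutoxy}-6-methylbenzene-1,3-dicarboxylate; 10 methyl 4-[(tert-butyldimethylsilyl)oxy]but-2-ynoate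
Product: 13 4-(benzyloxy)-3-[(benzyloxy)carbonyl]-2-({6-[(benzyloxy)methyl]-5,7-dihydroxy-1-oxo-1,3-dihydro-2-benzofuran-4-yl}oxy)-6-methylbenzoic acid, via bis-silyl diene 11 (not isolated), via cyclohexadiene cycloadduct 12 (not isolated)
Conditions: Me3SiOTf, Et3N, Et2O, 0 °C; filter, concentrate; 10, PhMe, 90 °C; Bu4NF, THF, 0 °C to rt; cold 0.5 M HCl work-up
Reagents that add atoms: none
Why: Proposed new method: the 1-methoxy-1,3-bis(silyloxy)diene 11 is nucleophilic at C-4 (the aryloxy-bearing terminus), so it should bond there to the β-carbon of ynoate 10 and close from the ketal carbon C-1 onto the α-carbon (concerted Diels–Alder or stepwise Mukaiyama–Michael/ring closure, same regiochemistry), after which fluoride removes the silyl groups, the ketal carbon loses methoxide and C-4 its proton (aromatisation is only possible with the aryloxy group retained), the freed CH2O– closes the phthalide on the neighbouring methyl ester and the silylethyl ester fragments to the acid; the closest known reaction types are Diels–Alder benzannulations of Chan/Brassard-type silyloxy dienes with alkynoates to salicylates and phthalides and the construction of diaryl ethers from 4-aryloxy-1,3-bis(silyloxy)dienes, and the transient stereocentres of 12 vanish on aromatisation.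

Step 9
Reactants: 13 4-(benzyloxy)-3-[(benzyloxy)carbonyl]-2-({6-[(benzyloxy)methyl]-5,7-dihydroxy-1-oxo-1,3-dihydro-2-benzofuran-4-yl}oxy)-6-methylbenzoic acid
Product: 14 tri-O-benzyl conneotricone (target with the CO2H as benzyl ester and with the ring A phenol and the CH2OH as benzyl ethers)
Conditions: DCC, DMAP (cat.), CH2Cl2 (2 mM), rt
Reagents that add atoms: none
Why: Carbodiimide lactonisation of a 2-aryloxybenzoic acid onto the ortho phenol of the other ring is the classical closure of the depsidone ring, and here only the phenol next to the ether oxygen can reach the activated acid while the second carboxyl is blocked as its benzyl ester, so the regiochemistry is fixed.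

Step 10
Reactants: 14 tri-O-benzyl conneotricone
Product: 15 conneotricone
Conditions: H2 (1 atm), Pd/C (10 wt %), EtOAc/THF, rt
Reagents that add atoms: none
Why: Hydrogenolysis removes the benzyl ester and both benzyl ethers without touching the aryl ester or the lactone, and the benzylic C–O bond of the product sits on a hexasubstituted ring that adsorbs poorly on palladium, so over-reduction to the methyl compound should be slow.

**Compound list**
1 | 2,6-dihydroxy-4-methylbenzoic acid | Cc1cc(O)c(C(=O)O)c(O)c1 | starting material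
2 | benzyl 2-(benzyloxy)-6-hydroxy-4-methylbenzoate | Cc1cc(O)c(C(=O)OCc2ccccc2)c(OCc2ccccc2)c1 | intermediate
3 | benzyl 6-(benzyloxy)-3-formyl-2-hydroxy-4-methylbenzoate | Cc1cc(OCc2ccccc2)c(C(=O)OCc2ccccc2)c(O)c1C=O | intermediate
4 | 4-(benzyloxy)-3-[(benzyloxy)carbonyl]-2-hydroxy-6-methylbenzoic acid | Cc1cc(OCc2ccccc2)c(C(=O)OCc2ccccc2)c(O)c1C(=O)O | intermediate
5 | 3-benzyl 1-[2-(trimethylsilyl)ethyl] 4-(benzyloxy)-2-hydroxy-6-methylbenzene-1,3-dicarboxylate | Cc1cc(OCc2ccccc2)c(C(=O)OCc2ccccc2)c(O)c1C(=O)OCC[Si](C)(C)C | intermediate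
6 | methyl 4-chloro-3-oxobutanoate | COC(=O)CC(=O)CCl | starting material
7 | 3-benzyl 1-[2-(trimethylsilyl)ethyl] 4-(benzyloxy)-2-(4-methoxy-2,4-dioxobutoxy)-6-methylbenzene-1,3-dicarboxylate | Cc1cc(OCc2ccccc2)c(C(=O)OCc2ccccc2)c(OCC(=O)CC(=O)OC)c1C(=O)OCC[Si](C)(C)C | intermediate
8 | 3-benzyl 1-[2-(trimethylsilyl)ethyl] 4-(benzyloxy)-2-{3-[(benzyloxy)methyl]-4-methoxy-2,4-dioxobutoxy}-6-methylbenzene-1,3-dicarboxylate (racemic) | Cc1cc(OCc2ccccc2)c(C(=O)OCc2ccccc2)c(OCC(=O)C(COCc2ccccc2)C(=O)OC)c1C(=O)OCC[Si](C)(C)C | intermediate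
9 | methyl 4-hydroxybut-2-ynoate | COC(=O)C#CCO | starting material
10 | methyl 4-[(tert-butyldimethylsilyl)oxy]but-2-ynoate | COC(=O)C#CCO[Si](C)(C)C(C)(C)C | intermediate
11 | 1-methoxy-1,3-bis(trimethylsilyloxy)buta-1,3-diene carrying 2-[(benzyloxy)methyl] and 4-aryloxy (aryl = ring A of 8; E/Z mixture) | Cc1cc(OCc2ccccc2)c(C(=O)OCc2ccccc2)c(OC=C(O[Si](C)(C)C)C(COCc2ccccc2)=C(OC)O[Si](C)(C)C)c1C(=O)OCC[Si](C)(C)C | intermediate
12 | methyl 3-aryloxy-5-[(benzyloxy)methyl]-2-{[(tert-butyldimethylsilyl)oxy]methyl}-6-methoxy-4,6-bis(trimethylsilyloxy)cyclohexa-1,4-diene-1-carboxylate (aryl = ring A of 8; stereoisomer mixture) | COC(=O)C1=C(CO[Si](C)(C)C(C)(C)C)C(Oc2c(C(=O)OCC[Si](C)(C)C)c(C)cc(OCc3ccccc3)c2C(=O)OCc2ccccc2)C(O[Si](C)(C)C)=C(COCc2ccccc2)C1(OC)O[Si](C)(C)C | intermediate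
13 | 4-(benzyloxy)-3-[(benzyloxy)carbonyl]-2-({6-[(benzyloxy)methyl]-5,7-dihydroxy-1-oxo-1,3-dihydro-2-benzofuran-4-yl}oxy)-6-methylbenzoic acid | Cc1cc(OCc2ccccc2)c(C(=O)OCc2ccccc2)c(Oc2c(O)c(COCc3ccccc3)c(O)c3c2COC3=O)c1C(=O)O | intermediate
14 | tri-O-benzyl conneotricone (benzyl ester; benzyl ethers at ring A phenol and at CH2OH) | Cc1cc(OCc2ccccc2)c(C(=O)OCc2ccccc2)c2c1C(=O)Oc1c(COCc3ccccc3)c(O)c3c(c1O2)COC3=O | intermediate
15 | conneotricone | Cc1cc(O)c(C(=O)O)c2c1C(=O)Oc1c(CO)c(O)c3c(c1O2)COC3=O | target

**Step count:** 10 steps in total; longest linear sequence 9 steps (steps 1–6 and 8–10 from 1).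

**Steps most likely to fail**

Step 8 (cycloaddition of a hindered diene with a 3-substituted ynoate). If the ynoate is too sluggish, set out again from 8 through diene 11 and use 4-bromofuran-2(5H)-one as a cyclic dienophile with the lactone already in place. The [4+2] reaction, with the same orientation, gives the bromo lactone cycloadduct F1. The same Bu4NF treatment then eliminates HBr and methanol, aromatises the ring and cleaves the silylethyl ester, and the route is rejoined at 13.

Step 5 (O-alkylation of a hindered, chelated phenol with a base-sensitive chloro keto ester). If self-condensation of 6 wins, set out from 5 and alkylate with methyl (E)-4-bromo-3-methoxybut-2-enoate (K2CO3, acetone), a non-enolisable allylic bromide. This gives the methyl enol ether F2, and brief treatment with 1 M HCl in THF unmasks the ketone to rejoin the route at 7.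

Step 6 (C- versus O-alkylation with the chloromethyl ether). If O-alkylation or loss of benzyl alcohol dominates, set out from 7 and silylate (Me3SiCl, Et3N) to the silyl enol ether F3. Alkylating F3 with BnOCH2Cl and catalytic ZnBr2 in CH2Cl2 (Lewis-acid alkylation of a silyl enol ether, which occurs at carbon only) rejoins the route at 8.

**Further compounds**
F1 | step 8 | 3a-bromo-4-aryloxy-6-[(benzyloxy)methyl]-7-methoxy-5,7-bis(trimethylsilyloxy)-3a,4,7,7a-tetrahydro-2-benzofuran-1(3H)-one (aryl = ring A of 8; stereoisomer mixture) | COC1(O[Si](C)(C)C)C(COCc2ccccc2)=C(O[Si](C)(C)C)C(Oc2c(C(=O)OCC[Si](C)(C)C)c(C)cc(OCc3ccccc3)c2C(=O)OCc2ccccc2)C2(Br)COC(=O)C12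
F2 | step 5 | 3-benzyl 1-[2-(trimethylsilyl)ethyl] 4-(benzyloxy)-2-{[(2E)-2,4-dimethoxy-4-oxobut-2-en-1-yl]oxy}-6-methylbenzene-1,3-dicarboxylate | Cc1cc(OCc2ccccc2)c(C(=O)OCc2ccccc2)c(OC/C(OC)=C\C(=O)OC)c1C(=O)OCC[Si](C)(C)C
F3 | step 6 | 3-benzyl 1-[2-(trimethylsilyl)ethyl] 4-(benzyloxy)-2-{[4-methoxy-4-oxo-2-(trimethylsilyloxy)but-2-en-1-yl]oxy}-6-methylbenzene-1,3-dicarboxylate | Cc1cc(OCc2ccccc2)c(C(=O)OCc2ccccc2)c(OCC(O[Si](C)(C)C)=CC(=O)OC)c1C(=O)OCC[Si](C)(C)C
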